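(The runs come from a simulation from invented constants; noise was put on by code.)

I had no constants for this flask, and a fitted set from so few readings would have told me less than a count, so I chose the next charge by counting.

| setting | summer | midnight | spring | cedar | larch | birch | maple | ash |
|---|---|---|---|---|---|---|---|---|
| starting material | 0.050 M | 0.050 M | 0.050 M | 0.015 M | 0.050 M | 0.15 M | 0.030 M | 0.050 M |
| second substrate | 1 equiv | 1 equiv | 0.62 equiv | 1.00 equiv | 0.500 equiv | 1.00 equiv | 0.250 equiv | 1.00 equiv |
| reagent | 3 equiv | 3 equiv | 3 equiv | 3.00 equiv | 3.00 equiv | 2.00 equiv | 3.00 equiv | 3.00 equiv |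
| free catalyst | 2 mol% | 5.5 mol% | 7.2 mol% | 2.5 mol% | 7.2 mol% | 7.2 mol% | 7.2 mol% | 7.2 mol% |
| remark | run made earlier | run made earlier | run made earlier |  |  |  |  |  |
| time |  |  |  | 20 h | 20 h | 20 h | 20 h | 20 h |

- summer (time / h: target / %, starting material / %): 2.00: 1.8, 97.8; 5.00: 1.2, 96.4; 10.0: 4.1, 94.6; 15.0: 3.9, 94.3
- midnight (time / h: target / %, starting material / %): 4.00: 4.3, 93.4; 8.00: 7.5, 89.7; 10.0: 9.4, 86.6; 15.0: 11.6, 82.2
- spring (time / h: target / %, starting material / %): 1.00: 0.5, 93.3; 2.50: 2.4, 93.4; 6.00: 8.4, 87.3; 15.0: 16.3, 77.7

(scatter of a reading: 1 percentage point)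

- the analysis behind the earlier runs scatters by 1 percentage point, standard deviation
- a reading or a percentage of target counts all its forms, free or not

1. ranking by amount of target, in percent of the starting material charged, from high to low, at 20 h (cedar / larch / birch / maple / ash)
2. the amount of target, in percent of the starting material charged of the flask you put first, at 20 h
3. the amount of target, in percent of the starting material charged of the flask you put last, at 20 h

I wrote the balance of the free catalyst, taking each target as one pass through it:

target fraction = count × catalyst fraction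

The last reading of each run gave its count:

summer: 3.9 % / 2 mol% = 1.95
midnight: 11.6 % / 5.5 mol% = 2.11
spring: 16.3 % / 7.2 mol% = 2.26

Summer's count was about the same as midnight's, although the loading differed, so I let the count stand for these flasks whatever their loading. The midnight run gained 0.400 in count from 10.0 h to 15.0 h, and I allowed the same gain again. That made the count at 20 h, target formed per catalyst charged (the turnover number), equal to 2.51. It is an extrapolation: the midnight run was last read at 15.0 h, so the count rests on that assumed gain as well as on readings with a scatter of 1 percentage point.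

ash: 2.51 × 7.2 mol% = 18.1 %
cedar, if the count carried over: 2.51 × 2.5 mol% = 6.27 %

These counts were read at 0.050 M, but cedar stands at 0.015 M. Ash repeated a known concentration and loading, so I charged cedar next, as the test of the count.

The forecast ranked ash > larch > birch > maple > cedar, with 19 % first (range 16 % to 24 %) and 6 % last (range 3.5 % to 9 %), against my 18.1 % for ash. Of one flask it said: “Birch is untested in concentration and reagent, so uncertain”.

The flasks gave birch > larch > ash > maple > cedar, with birch at 24.2 % and cedar at 2.31 %.

    free catalyst + target ⇌ idle complex, settled at all times (K = 11.0 M⁻¹)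
    reagent + catalyst intermediate A → free catalyst + target (k = 3.20 M⁻¹ h⁻¹)
    reagent + catalyst intermediate B → free catalyst + second product (k = 12.0 M⁻¹ h⁻¹)
    starting material + free catalyst ⇌ catalyst intermediate A (K = 700 M⁻¹, k = 30.0 M⁻¹ h⁻¹)
    starting material + free catalyst → spent catalyst (k = 7.00 M⁻¹ h⁻¹)
    second substrate + free catalyst ⇌ catalyst intermediate B (K = 3500 M⁻¹, k = 69.0 M⁻¹ h⁻¹)

Ash's count came to 2.44, but cedar's came to 0.923, lower than the 2.51 I had reckoned. I carried cedar's count to its neighbour, the same flask with 10 mol% of free catalyst:

0.923 × 10 mol% = 9.23 %

That neighbour gave 8.84 %, a count of 0.884. At 20.0 h, spent catalyst stood at 34.7 % of the catalyst charged in the neighbour and at 35.3 % in cedar.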